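**Plan**

1. Numbering: norbornane C1 (bridgehead next to spiro C2), C3 (CMe2), C4, C5, C6, C7 (CH2 bridge); chromane atoms are primed. Cuts, in order: the two CHO groups; the C4'–isobutyl bond; then in one stroke C7–C4 and C3–C2; then the pyranone ring (C2'–C3' by Claisen acylation, O–C2' by cyclodehydration); last the C1–C7 arm (auxiliary alkylation) and the CH=CMe2 alkene (Wittig).
2. Enabling feature: C7 and C2 stand 1,3 across C1, and C2 is also C2' of the chromane. At the chromone oxidation level (C4'=O as temporary activator) C2 is an electrophilic β-carbon, while C4–C3 is the CH=CMe2 end of a chain tethered to C1 through C6–C5. A radical at C7 can therefore add across C4=C3 and end on C2 (radical [3+2] annulation).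
3. Forward order: acyclic (R)-succinate half-ester → chromone (pyranone ring) → cyclopentane and bicyclo[2.2.1]heptane with the spiro C–O centre in one operation → isobutyl at C4' → free phenols → two formyl groups.
4. Stereochemistry: C1 from alkylation of the (S)-4-benzyloxazolidinone imide; C4 and spiro C2 relayed from C1 in the bicyclisation (only the cis closure can finish; ring oxygen endo, C3' exo); C4' from hydrogenation of the chromene anti to the CMe2 group (isobutyl cis to C3).
5. Helpers removed later: CO2H on C7 (lost as CO2 in the key step), the C4' carbonyl (becomes the isobutyl-bearing carbon), benzyl ethers (hydrogenolysis).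

Key step: step 8

**Route**

Step 1
Reactants: 1 (4-carboxybutyl)triphenylphosphonium bromide
Product: 3 6-methylhept-5-enoic acid, via carboxylate ylide 2 (not isolated)
Conditions: NaN(SiMe3)2 (2.1 equiv), THF, 0 °C; acetone, 0 °C → rt; aq. HCl
Reagents that add atoms: acetone, CC(C)=O
Why: Wittig olefination of the unstabilised carboxylate ylide with acetone should give the trisubstituted Me2C=CH alkene, which carries no stereo-element.

Step 2
Reactants: 3 6-methylhept-5-enoic acid; 4 (4S)-4-benzyl-1,3-oxazolidin-2-one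
Product: 6 (4S)-4-benzyl-3-(6-methylhept-5-enoyl)-1,3-oxazolidin-2-one, via mixed pivalic anhydride 5 (not isolated)
Conditions: t-BuCOCl, Et3N, THF, −20 °C; then LiCl, 4, −20 °C → rt
Reagents that add atoms: none
Why: N-acylation of the oxazolidinone by the mixed anhydride should occur at the less hindered (non-pivaloyl) carbonyl, the standard one-pot imide formation.

Step 3
Reactants: 6 (4S)-4-benzyl-3-(6-methylhept-5-enoyl)-1,3-oxazolidin-2-one
Product: 8 tert-butyl (3R)-3-{[(4S)-4-benzyl-2-oxo-1,3-oxazolidin-3-yl]carbonyl}-7-methyloct-6-enoate, via sodium Z-enolate 7 (not isolated)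
Conditions: NaN(SiMe3)2, THF, −78 °C; BrCH2CO2t-Bu, −78 → −40 °C
Reagents that add atoms: tert-butyl bromoacetate, BrCC(=O)OC(C)(C)C
Why: Evans alkylation, in which the chelated Z-enolate is alkylated on the face opposite the benzyl group, should set the (R) centre that becomes C1.

Step 4
Reactants: 8 tert-butyl (3R)-3-{[(4S)-4-benzyl-2-oxo-1,3-oxazolidin-3-yl]carbonyl}-7-methyloct-6-enoate
Product: 10 (2R)-2-(2-tert-butoxy-2-oxoethyl)-6-methylhept-5-enoic acid, via lithium peroxycarboxylate 9 (not isolated)
Conditions: LiOH, H2O2 (30% aq.), THF–H2O, 0 °C; then aq. Na2SO3; HCl to pH 3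
Reagents that add atoms: hydrogen peroxide, OO (as lithium hydroperoxide, [Li+].[O-]O)
Why: Hydroperoxide cleaves the exocyclic imide carbonyl selectively, leaving the tert-butyl ester and the α-stereocentre untouched (standard auxiliary removal).

Step 5
Reactants: 11 1-(2,4,6-trihydroxyphenyl)ethan-1-one
Product: 12 1-[2,4-bis(benzyloxy)-6-hydroxyphenyl]ethan-1-one
Conditions: BnBr (2.1 equiv), K2CO3, DMF, rt
Reagents that add atoms: benzyl bromide, BrCc1ccccc1
Why: Williamson etherification should stop at the bis-ether because the remaining hydroxyl is deactivated by its hydrogen bond to the ketone.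

Step 6
Reactants: 10 (2R)-2-(2-tert-butoxy-2-oxoethyl)-6-methylhept-5-enoic acid; 12 1-[2,4-bis(benzyloxy)-6-hydroxyphenyl]ethan-1-one
Product: 15 tert-butyl (3R)-3-{3-[2,4-bis(benzyloxy)-6-hydroxyphenyl]-3-oxopropanoyl}-7-methyloct-6-enoate, via acyl imidazolide 13 (not isolated), via dilithium dianion 14 (not isolated)
Conditions: 10, 1,1'-carbonyldiimidazole, THF, rt; separately 12, LiN(SiMe3)2 (4.2 equiv), THF, −78 °C; combine at −78 → −20 °C; AcOH quench
Reagents that add atoms: none
Why: Claisen-type C-acylation of the ketone enolate by the acyl imidazolide gives the 1,3-diketone, whose immediate conversion into the diketonate at low temperature should protect the α-stereocentre.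

Step 7
Reactants: 15 tert-butyl (3R)-3-{3-[2,4-bis(benzyloxy)-6-hydroxyphenyl]-3-oxopropanoyl}-7-methyloct-6-enoate
Product: 17 (3R)-3-[5,7-bis(benzyloxy)-4-oxo-4H-chromen-2-yl]-7-methyloct-6-enoic acid, via chromone tert-butyl ester 16 (not isolated)
Conditions: TsOH·H2O (0.2 equiv), toluene, 40 °C, then 80 °C
Reagents that add atoms: none
Why: Acid-catalysed cyclodehydration of the o-hydroxyaryl 1,3-diketone closes the pyranone ring, and continued heating with the sulfonic acid removes the tert-butyl group as isobutene without a nucleophile that could add to the alkene.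

Step 8
Reactants: 17 (3R)-3-[5,7-bis(benzyloxy)-4-oxo-4H-chromen-2-yl]-7-methyloct-6-enoic acid
Product: 18 (1R,2R,4S)-5',7'-bis(benzyloxy)-3,3-dimethylspiro[bicyclo[2.2.1]heptane-2,2'-chroman]-4'-one (ring oxygen endo, C3' exo)
Conditions: Ir[dF(CF3)ppy]2(dtbbpy)PF6 (2 mol %), K2HPO4, DMF (0.01 M), 450 nm LEDs, 40 °C, Ar
Reagents that add atoms: none
Why: The excited trivalent iridium complex oxidises the carboxylate of 17 and CO2 is lost; the primary radical on the CH2 group (future C7) closes 5-exo-trig onto the CH end of the Me2C=CH alkene (new C7–C4 bond) to give a tertiary Me2C radical, which adds 5-exo-trig to C2' of the chromone, the β-carbon of the vinylogous ester (new C3–C2 bond, Giese addition), and the α-keto radical is reduced by the divalent iridium complex and protonated. The closest known reaction type is the decarboxylative photoredox Giese addition run as a tandem 5-exo/5-exo radical cyclisation, a radical [3+2] annulation of a homoallyl-type radical with an alkene. The first closure makes the cyclopentane C1–C7–C4–C5–C6 and the second the five-membered ring C1–C2–C3–C4–C7, which together are the bicyclo[2.2.1]heptane carrying the spiro carbon. C4 is controlled by the (R) centre at C1, because only the cyclopentyl radical with the Me2C and chromonyl groups cis can reach C2', and the spiro centre C2 by the rotamer of the planar chromone in the second closure, where the larger C3'–H edge should take the exo side and the ring oxygen the endo side. The step needs attack at the CH terminus (secured by the tertiary radical so formed), the cis mode of the first closure (not strongly biased by the substrate, so the unproductive trans radical is the expected loss, kept small by warming and high dilution), and no net 1,2-shift of the chromonyl group through 3-exo attack on C2', which the absence of a stoichiometric hydrogen donor should keep reversible.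

Step 9
Reactants: 18 (1R,2R,4S)-5',7'-bis(benzyloxy)-3,3-dimethylspiro[bicyclo[2.2.1]heptane-2,2'-chroman]-4'-one
Product: 20 (1R,2S,4S)-5',7'-bis(benzyloxy)-3,3-dimethyl-4'-(2-methylpropyl)spiro[bicyclo[2.2.1]heptane-2,2'-chromene], via tertiary alcohol 19 (not isolated)
Conditions: i-BuMgCl, LaCl3·2LiCl, THF, 0 °C; aq. NH4Cl; then pyridinium p-toluenesulfonate (cat.), toluene, 50 °C
Reagents that add atoms: isobutylmagnesium chloride, CC(C)C[Mg]Cl
Why: The lanthanum-modified Grignard reagent should add 1,2 to the hindered ketone without enolisation or β-hydride reduction, and mild acid dehydrates the tertiary alcohol through the doubly oxygen-stabilised benzylic cation toward the ring CH2 to give the conjugated 2H-chromene (the C2 descriptor changes only through CIP priorities).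

Step 10
Reactants: 20 (1R,2S,4S)-5',7'-bis(benzyloxy)-3,3-dimethyl-4'-(2-methylpropyl)spiro[bicyclo[2.2.1]heptane-2,2'-chromene]
Product: 21 (1R,2R,4S,4'S)-3,3-dimethyl-4'-(2-methylpropyl)spiro[bicyclo[2.2.1]heptane-2,2'-chromane]-5',7'-diol
Conditions: H2 (4 atm), 10% Pd/C, EtOAc–EtOH, rt
Reagents that add atoms: none
Why: Heterogeneous hydrogenation should deliver hydrogen to C3'=C4' from the face of the bridgehead C1–H, anti to the CMe2 group whose exo methyl eclipses C3', which sets (4'S) with isobutyl cis to C3, while both benzyl ethers are hydrogenolysed in the same operation.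

Step 11
Reactants: 21 (1R,2R,4S,4'S)-3,3-dimethyl-4'-(2-methylpropyl)spiro[bicyclo[2.2.1]heptane-2,2'-chromane]-5',7'-diol
Product: 23 (1R,2R,4S,4'S)-5',7'-dihydroxy-3,3-dimethyl-4'-(2-methylpropyl)spiro[bicyclo[2.2.1]heptane-2,2'-chromane]-6',8'-dicarbaldehyde (CNP0150011.1), via bis-iminium salt 22 (not isolated)
Conditions: POCl3, DMF, EtOAc, 0 °C → rt; then H2O, 60 °C
Reagents that add atoms: N,N-dimethylformamide, CN(C)C=O (formyl CH, through the chloroiminium salt); water, O (carbonyl oxygen)
Why: Double Vilsmeier–Haack formylation should take place at the only two free ring positions, C6' and C8', each activated by three oxygen donors, and hydrolysis of the bis-iminium salt gives the hydrogen-bonded dialdehyde without touching the stereocentres.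

**Compound list**

1 | (4-carboxybutyl)triphenylphosphonium bromide | OC(=O)CCCC[P+](c1ccccc1)(c1ccccc1)c1ccccc1.[Br-] | starting material
2 | sodium 5-(triphenyl-λ5-phosphanylidene)pentanoate (carboxylate ylide) | [Na+].[O-]C(=O)CCCC=P(c1ccccc1)(c1ccccc1)c1ccccc1 | intermediate
3 | 6-methylhept-5-enoic acid | CC(C)=CCCCC(=O)O | intermediate
4 | (4S)-4-benzyl-1,3-oxazolidin-2-one | O=C1N[C@@H](Cc2ccccc2)CO1 | starting material
5 | 6-methylhept-5-enoic pivalic anhydride | CC(C)=CCCCC(=O)OC(=O)C(C)(C)C | intermediate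
6 | (4S)-4-benzyl-3-(6-methylhept-5-enoyl)-1,3-oxazolidin-2-one | CC(C)=CCCCC(=O)N1C(=O)OC[C@@H]1Cc1ccccc1 | intermediate
7 | sodium (Z)-enolate of 6 | [Na+].O=C1OC[C@H](Cc2ccccc2)N1/C([O-])=C/CCC=C(C)C | intermediate
8 | tert-butyl (3R)-3-{[(4S)-4-benzyl-2-oxo-1,3-oxazolidin-3-yl]carbonyl}-7-methyloct-6-enoate | CC(C)=CCC[C@H](CC(=O)OC(C)(C)C)C(=O)N1C(=O)OC[C@@H]1Cc1ccccc1 | intermediate
9 | lithium (2R)-2-(2-tert-butoxy-2-oxoethyl)-6-methylhept-5-eneperoxoate | [Li+].[O-]OC(=O)[C@@H](CC(=O)OC(C)(C)C)CCC=C(C)C | intermediate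
10 | (2R)-2-(2-tert-butoxy-2-oxoethyl)-6-methylhept-5-enoic acid | OC(=O)[C@@H](CC(=O)OC(C)(C)C)CCC=C(C)C | intermediate
11 | 1-(2,4,6-trihydroxyphenyl)ethan-1-one | CC(=O)c1c(O)cc(O)cc1O | starting material
12 | 1-[2,4-bis(benzyloxy)-6-hydroxyphenyl]ethan-1-one | CC(=O)c1c(O)cc(OCc2ccccc2)cc1OCc1ccccc1 | intermediate
13 | tert-butyl (3R)-3-(1H-imidazole-1-carbonyl)-7-methyloct-6-enoate | O=C(n1ccnc1)[C@@H](CC(=O)OC(C)(C)C)CCC=C(C)C | intermediate
14 | dilithium phenoxide-enolate of 12 | [Li+].[Li+].C=C([O-])c1c([O-])cc(OCc2ccccc2)cc1OCc1ccccc1 | intermediate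
15 | tert-butyl (3R)-3-{3-[2,4-bis(benzyloxy)-6-hydroxyphenyl]-3-oxopropanoyl}-7-methyloct-6-enoate | O=C(CC(=O)c1c(O)cc(OCc2ccccc2)cc1OCc1ccccc1)[C@@H](CC(=O)OC(C)(C)C)CCC=C(C)C | intermediate
16 | tert-butyl (3R)-3-[5,7-bis(benzyloxy)-4-oxo-4H-chromen-2-yl]-7-methyloct-6-enoate | O=c1cc([C@@H](CC(=O)OC(C)(C)C)CCC=C(C)C)oc2cc(OCc3ccccc3)cc(OCc3ccccc3)c12 | intermediate
17 | (3R)-3-[5,7-bis(benzyloxy)-4-oxo-4H-chromen-2-yl]-7-methyloct-6-enoic acid | O=c1cc([C@@H](CC(=O)O)CCC=C(C)C)oc2cc(OCc3ccccc3)cc(OCc3ccccc3)c12 | intermediate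
18 | (1R,2R,4S)-5',7'-bis(benzyloxy)-3,3-dimethylspiro[bicyclo[2.2.1]heptane-2,2'-chroman]-4'-one | O=C1C[C@@]2(Oc3cc(OCc4ccccc4)cc(OCc4ccccc4)c31)[C@@H]1CC[C@@H](C1)C2(C)C | intermediate
19 | (1R,2R,4S)-5',7'-bis(benzyloxy)-3,3-dimethyl-4'-(2-methylpropyl)spiro[bicyclo[2.2.1]heptane-2,2'-chroman]-4'-ol (either C4' epimer) | CC(C)CC1(O)C[C@@]2(Oc3cc(OCc4ccccc4)cc(OCc4ccccc4)c31)[C@@H]1CC[C@@H](C1)C2(C)C | intermediate
20 | (1R,2S,4S)-5',7'-bis(benzyloxy)-3,3-dimethyl-4'-(2-methylpropyl)spiro[bicyclo[2.2.1]heptane-2,2'-chromene] | CC(C)CC1=C[C@@]2(Oc3cc(OCc4ccccc4)cc(OCc4ccccc4)c31)[C@@H]1CC[C@@H](C1)C2(C)C | intermediate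
21 | (1R,2R,4S,4'S)-3,3-dimethyl-4'-(2-methylpropyl)spiro[bicyclo[2.2.1]heptane-2,2'-chromane]-5',7'-diol | CC(C)C[C@H]1C[C@@]2(Oc3cc(O)cc(O)c31)[C@@H]1CC[C@@H](C1)C2(C)C | intermediate
22 | 6',8'-bis[(dimethyliminio)methyl] derivative of 21, dichloride | CC(C)C[C@H]1C[C@@]2(Oc3c(C=[N+](C)C)c(O)c(C=[N+](C)C)c(O)c31)[C@@H]1CC[C@@H](C1)C2(C)C.[Cl-].[Cl-] | intermediate
23 | (1R,2R,4S,4'S)-5',7'-dihydroxy-3,3-dimethyl-4'-(2-methylpropyl)spiro[bicyclo[2.2.1]heptane-2,2'-chromane]-6',8'-dicarbaldehyde | CC(C)C[C@H]1C[C@@]2(Oc3c(C=O)c(O)c(C=O)c(O)c31)[C@@H]1CC[C@@H](C1)C2(C)C | target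

**Step count and risks**

Total step count: 11. Longest linear sequence: 10 steps (steps 1–4 and 6–11; step 5 is a one-step side branch).

Steps most likely to fail:

Step 8. Three processes can drain material. The first 5-exo closure can go through the chair-like transition state with the chromonyl group equatorial, which gives the trans cyclopentyl radical that cannot reach C2'. The primary radical can attack C2' in a 3-exo sense and reopen to the secondary radical, a net 1,2-shift of the chromonyl group. The second closure can occur from the other chromone rotamer, placing the ring oxygen exo. The fallback builds the same spiro ketone by carbonyl chemistry on a preformed norbornane. It sets out from 12 and comes back at 18. Purchased (1S,4R)-(−)-camphene (its enantiomeric purity would have to be upgraded) would be ozonised (O3, CH2Cl2–MeOH, −78 °C; Me2S) to (1R,4S)-3,3-dimethylbicyclo[2.2.1]heptan-2-one F1. The dianion 14 made from 12 with LiN(SiMe3)2 would add to it to give the aldol adduct 1-[2,4-bis(benzyloxy)-6-hydroxyphenyl]-2-[(1R,4S)-2-hydroxy-3,3-dimethylbicyclo[2.2.1]heptan-2-yl]ethan-1-one F2. Dehydration with Burgess reagent would give the enone 1-[2,4-bis(benzyloxy)-6-hydroxyphenyl]-2-[(1R,4S)-3,3-dimethylbicyclo[2.2.1]heptan-2-ylidene]ethan-1-one F3, and base-mediated 6-endo oxa-Michael closure (K2CO3, MeOH) would give 18, with the spiro configuration then under thermodynamic control.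

Step 6. The α-stereocentre of the acyl imidazolide can lose configurational integrity under excess amide base, and again in step 7 through acid-catalysed enolisation of the diketone toward that carbon. The fallback closes the pyranone by a neutral intramolecular Wittig reaction on an ester carbonyl. It sets out from 12 (and uses 10) and comes back at 16, which the conditions of step 7 convert into 17. α-Bromination of 12 (CuBr2, EtOAc–CHCl3, reflux) would give 1-[2,4-bis(benzyloxy)-6-hydroxyphenyl]-2-bromoethan-1-one F4, and PPh3 would give {2-[2,4-bis(benzyloxy)-6-hydroxyphenyl]-2-oxoethyl}triphenylphosphonium bromide F5. O-Acylation of its phenol with 10 (N,N'-diisopropylcarbodiimide, 4-dimethylaminopyridine cat.) would give the aryl ester phosphonium bromide F6. Aqueous Na2CO3 would liberate the acyl-stabilised ylide F7, which on heating in toluene should olefinate the ester carbonyl and give 16.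

Step 10. Hydrogen can be delivered to the wrong face (syn to CMe2), or reduction of the hindered trisubstituted chromene can stall. The fallback replaces syn addition on a metal surface by hydride capture of a planar benzylic cation. It sets out from 19 (isolated after the Grignard addition of step 9) and comes back at 21. Ionic hydrogenation (Et3SiH, CF3CO2H, CH2Cl2, −78 → −40 °C), with hydride approaching anti to the CMe2 group, would give (1R,2R,4S,4'S)-5',7'-bis(benzyloxy)-3,3-dimethyl-4'-(2-methylpropyl)spiro[bicyclo[2.2.1]heptane-2,2'-chromane] F8, and hydrogenolysis (H2, 10% Pd/C, EtOAc) would then give 21.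

**Further compounds**

F1 | step 8 | (1R,4S)-3,3-dimethylbicyclo[2.2.1]heptan-2-one | O=C2[C@@H]1CC[C@@H](C1)C2(C)C
F2 | step 8 | 1-[2,4-bis(benzyloxy)-6-hydroxyphenyl]-2-[(1R,4S)-2-hydroxy-3,3-dimethylbicyclo[2.2.1]heptan-2-yl]ethan-1-one | O=C(CC2(O)[C@@H]1CC[C@@H](C1)C2(C)C)c1c(O)cc(OCc2ccccc2)cc1OCc1ccccc1
F3 | step 8 | 1-[2,4-bis(benzyloxy)-6-hydroxyphenyl]-2-[(1R,4S)-3,3-dimethylbicyclo[2.2.1]heptan-2-ylidene]ethan-1-one | O=C(C=C2[C@@H]1CC[C@@H](C1)C2(C)C)c1c(O)cc(OCc2ccccc2)cc1OCc1ccccc1
F4 | step 6 | 1-[2,4-bis(benzyloxy)-6-hydroxyphenyl]-2-bromoethan-1-one | O=C(CBr)c1c(O)cc(OCc2ccccc2)cc1OCc1ccccc1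
F5 | step 6 | {2-[2,4-bis(benzyloxy)-6-hydroxyphenyl]-2-oxoethyl}triphenylphosphonium bromide | O=C(C[P+](c1ccccc1)(c1ccccc1)c1ccccc1)c1c(O)cc(OCc2ccccc2)cc1OCc1ccccc1.[Br-]
F6 | step 6 | (2-{2,4-bis(benzyloxy)-6-[(2R)-2-(2-tert-butoxy-2-oxoethyl)-6-methylhept-5-enoyloxy]phenyl}-2-oxoethyl)triphenylphosphonium bromide | O=C(C[P+](c1ccccc1)(c1ccccc1)c1ccccc1)c1c(OC(=O)[C@@H](CC(=O)OC(C)(C)C)CCC=C(C)C)cc(OCc2ccccc2)cc1OCc1ccccc1.[Br-]
F7 | step 6 | 3,5-bis(benzyloxy)-2-[2-(triphenyl-λ5-phosphanylidene)acetyl]phenyl (2R)-2-(2-tert-butoxy-2-oxoethyl)-6-methylhept-5-enoate | O=C(C=P(c1ccccc1)(c1ccccc1)c1ccccc1)c1c(OC(=O)[C@@H](CC(=O)OC(C)(C)C)CCC=C(C)C)cc(OCc2ccccc2)cc1OCc1ccccc1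
F8 | step 10 | (1R,2R,4S,4'S)-5',7'-bis(benzyloxy)-3,3-dimethyl-4'-(2-methylpropyl)spiro[bicyclo[2.2.1]heptane-2,2'-chromane] | CC(C)C[C@H]1C[C@@]2(Oc3cc(OCc4ccccc4)cc(OCc4ccccc4)c31)[C@@H]1CC[C@@H](C1)C2(C)C
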